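**Plan**

Numbering: ring A carbons are C1 (quaternary), C2 (CHOH), C3 (alkylidene carbon) and C4–C6; C9 is the carbonyl carbon on C1; ring B carries primes; the linker carbons run from Ca (on C3) to Cd (on C3').
Retrosynthetic cuts, in order: the two C9–CH2(prenyl) bonds; the exocyclic double bonds C3'=Cd and C3=Ca; in each ring the C1–C6 bond; then the lactone C9(O)–O–C4 bond, C1–C2 (propionate aldol) and C3–C4 (glycolate aldol with acrolein).
Enabling feature: in each ring the quaternary C1 carries carbonyl C9 and lies between carbinol C2 and methylene C6, with oxygenated C3 and C4 beyond; C1–C6 is therefore the σ-bond of a [3,3] shift in the ketene acetal of a δ-lactone (C9 to O to C4) that bears the vinyl group C5=C6 on C4.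
Forward: two aldol reactions build the chain and give δ-lactone 12; inversion at C4 gives lactone 28; ring A arises from 12 and ring B from 28 by Ireland–Claisen rearrangement, leading to keto esters 18 and 34.
Joining: Wittig reaction of 18 with a four-carbon ylide, conversion of the chain end into a phosphonium salt, second Wittig reaction with 34; then both esters become prenyl ketones and the silyl ethers are removed last.
Stereochemistry: C3/C4 from the auxiliary-controlled glycolate aldol; C2 (R in both rings of the target) from the Evans propionate aldol; C1 by chirality transfer from C4 (vinyl cis to the C2 oxygen gives ring A, trans gives ring B); both Z-alkenes from Wittig reactions of α-silyloxy ketones.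

Key step: step 8

Remark: C3 of the lactones is oxidised to the ketone later; it is placed with its benzyloxy group cis to the C2 silyloxy group (the outcome of the syn glycolate aldol), and C2 carries the silyl ether that is kept to the last step.
Remark: the carbinol centres formed in step 25 arise as epimer mixtures and are erased in step 26, so they are drawn without configuration.
Remark: step 25 consumes two equivalents of prenyl chloride 39, one for each aldehyde group of 38.
Abbreviations: TBS = tert-butyldimethylsilyl, TES = triethylsilyl, Bn = benzyl.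

**Route**

Step 1
Reactants: 1 (R)-4-benzylthiazolidine-2-thione; 2 (benzyloxy)acetyl chloride
Product: 3 (R)-4-benzyl-3-[(benzyloxy)acetyl]thiazolidine-2-thione
Conditions: Et3N, DMAP (cat.), CH2Cl2, 0 °C to rt
Reagents that add atoms: none
Why: N-acylation of the thiazolidinethione by the acid chloride (amine base, DMAP catalysis) loads the glycolate unit on the auxiliary without touching the benzyl ether.

Step 2
Reactants: 3 (R)-4-benzyl-3-[(benzyloxy)acetyl]thiazolidine-2-thione; 4 acrolein
Product: 5 (R)-4-benzyl-3-[(2R,3S)-2-(benzyloxy)-3-hydroxypent-4-enoyl]thiazolidine-2-thione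
Conditions: TiCl4, i-Pr2NEt, N-methylpyrrolidin-2-one, CH2Cl2, 0 °C; then acrolein, −78 to 0 °C
Reagents that add atoms: none
Why: Titanium-enolate syn-aldol addition of an N-glycolyl thiazolidinethione: the Z-enolate reacts through a chair Zimmerman–Traxler transition state on the face away from the auxiliary benzyl group, which should set C3 (OBn) and C4 (OH) syn to one another with the 2R,3S configuration.

Step 3
Reactants: 5 (R)-4-benzyl-3-[(2R,3S)-2-(benzyloxy)-3-hydroxypent-4-enoyl]thiazolidine-2-thione
Product: 6 (R)-4-benzyl-3-[(2R,3S)-2-(benzyloxy)-3-(triethylsilyloxy)pent-4-enoyl]thiazolidine-2-thione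
Conditions: Et3SiOTf, 2,6-lutidine, CH2Cl2, −78 °C
Reagents that add atoms: triethylsilyl triflate, CC[Si](CC)(CC)OS(=O)(=O)C(F)(F)F
Why: Silylation of the secondary allylic alcohol with a silyl triflate and a hindered pyridine base; the TES group is chosen because it can later be removed in the presence of a TBS ether.

Step 4
Reactants: 6 (R)-4-benzyl-3-[(2R,3S)-2-(benzyloxy)-3-(triethylsilyloxy)pent-4-enoyl]thiazolidine-2-thione
Product: 7 (2R,3S)-2-(benzyloxy)-3-(triethylsilyloxy)pent-4-enal
Conditions: i-Bu2AlH, CH2Cl2, −78 °C; aq. potassium sodium tartrate (KNaC4H4O6)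
Reagents that add atoms: none
Why: Hydride reduction of the N-acyl thiazolidinethione, whose tetrahedral aluminate collapses only on work-up, gives the aldehyde directly and releases the auxiliary; at −78 °C the α-benzyloxy centre should not epimerise.

Step 5
Reactants: 7 (2R,3S)-2-(benzyloxy)-3-(triethylsilyloxy)pent-4-enal; 8 (S)-4-benzyl-3-propanoyloxazolidin-2-one
Product: 9 (S)-4-benzyl-3-[(2S,3S,4S,5S)-4-(benzyloxy)-3-hydroxy-2-methyl-5-(triethylsilyloxy)hept-6-enoyl]oxazolidin-2-one
Conditions: 8, Bu2BOTf, i-Pr2NEt, CH2Cl2, −78 to 0 °C; 7, −78 to 0 °C; pH 7 buffer, MeOH, H2O2, 0 °C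
Reagents that add atoms: none
Why: Evans syn-aldol reaction: the Z-dibutylboron enolate adds through a chair Zimmerman–Traxler transition state under auxiliary control and sets C1 and C2, and the resulting anti relation between the new C2 hydroxyl and the C3 benzyloxy group is also the Felkin–Anh/Cornforth preference of the α-alkoxy aldehyde, so reagent and substrate control reinforce each other.

Step 6
Reactants: 9 (S)-4-benzyl-3-[(2S,3S,4S,5S)-4-(benzyloxy)-3-hydroxy-2-methyl-5-(triethylsilyloxy)hept-6-enoyl]oxazolidin-2-one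
Product: 10 (S)-4-benzyl-3-[(2S,3S,4R,5S)-4-(benzyloxy)-3-(tert-butyldimethylsilyloxy)-2-methyl-5-(triethylsilyloxy)hept-6-enoyl]oxazolidin-2-one
Conditions: t-BuMe2SiOTf, 2,6-lutidine, CH2Cl2, 0 °C
Reagents that add atoms: tert-butyldimethylsilyl triflate, CC(C)(C)[Si](C)(C)OS(=O)(=O)C(F)(F)F
Why: Silyl triflate protection of the hindered secondary hydroxyl under non-basic conditions avoids retro-aldol cleavage; this ether stays until the last step.

Step 7
Reactants: 10 (S)-4-benzyl-3-[(2S,3S,4R,5S)-4-(benzyloxy)-3-(tert-butyldimethylsilyloxy)-2-methyl-5-(triethylsilyloxy)hept-6-enoyl]oxazolidin-2-one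
Product: 12 (3S,4S,5R,6S)-5-(benzyloxy)-4-(tert-butyldimethylsilyloxy)-6-ethenyl-3-methyloxan-2-one (lactone of the ring A series; vinyl, OTBS and OBn all cis), via hydroxy imide 11 (not isolated)
Conditions: HF·pyridine, pyridine, THF, 0 °C; then Et3N, DMAP (cat.), CH2Cl2, rt
Reagents that add atoms: none
Why: The allylic TES ether is cleaved much faster by buffered HF than the hindered TBS ether, and the freed C4 hydroxyl then attacks the imide carbonyl (6-exo-trig lactonisation by intramolecular acyl transfer) with loss of the oxazolidinone and retention at C4.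

Step 8
Reactants: 12 (3S,4S,5R,6S)-5-(benzyloxy)-4-(tert-butyldimethylsilyloxy)-6-ethenyl-3-methyloxan-2-one
Product: 15 (1R,2S,3R)-3-(benzyloxy)-2-(tert-butyldimethylsilyloxy)-1-methylcyclohex-4-ene-1-carboxylic acid (methyl, OTBS and OBn cis; CO2H trans to them), via silyl ketene acetal 13 (not isolated), via trimethylsilyl ester 14 (not isolated)
Conditions: Me3SiCl, Et3N, THF, −78 °C; LiN(i-Pr)2 added slowly, −78 °C to rt; toluene, 110 °C; then 1 M HCl, THF
Reagents that add atoms: none
Why: LiN(i-Pr)2 removes the C1 proton while Me3SiCl already present traps the enolate on oxygen, giving the cyclic ketene acetal 13 whose double-bond geometry is fixed by the lactone ring; on heating, the terminal carbon C6 of the C4 vinyl group bonds to C1 as the allylic C4–O bond breaks in a concerted suprafacial [3,3] shift (Ireland–Claisen rearrangement), and acid hydrolysis of silyl ester 14 releases acid 15. The closest known reaction type is the Ireland–Claisen rearrangement of silyl ketene acetals of 6-alkenyl δ-lactones to cyclohexenecarboxylic acids. Ring A closes through the C1–C6 bond in a pericyclic, boat-like (bicyclo[2.2.2]octene-type) transition state and not by an exo or endo ionic cyclisation, the former ring oxygen leaving the ring as a carboxyl oxygen. The only new stereocentre, quaternary C1, is controlled by C4: the vinyl group can reach C1 only across the lactone face on which it stands, which is also the face of the C2 silyloxy group, so the methyl group ends up cis to the C2 oxygen (1R) while C4 becomes sp2. The step needs O-silylation to outrun β-elimination of the C2 silyloxy group from the lithium enolate, which is secured by having Me3SiCl/Et3N mixed with the lactone at −78 °C before the base is added; no regiocontrol is needed because C1 carries the only acidic proton next to C9.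

Step 9
Reactants: 15 (1R,2S,3R)-3-(benzyloxy)-2-(tert-butyldimethylsilyloxy)-1-methylcyclohex-4-ene-1-carboxylic acid
Product: 16 methyl (1R,2S,3R)-3-(benzyloxy)-2-(tert-butyldimethylsilyloxy)-1-methylcyclohex-4-ene-1-carboxylate
Conditions: MeI, K2CO3, DMF, rt
Reagents that add atoms: iodomethane, CI
Why: SN2 O-methylation of the carboxylate, preferred over Fischer esterification for an acid on a quaternary carbon, masks C9 for the ylide chemistry.

Step 10
Reactants: 16 methyl (1R,2S,3R)-3-(benzyloxy)-2-(tert-butyldimethylsilyloxy)-1-methylcyclohex-4-ene-1-carboxylate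
Product: 17 methyl (1R,2S,3R)-2-(tert-butyldimethylsilyloxy)-3-hydroxy-1-methylcyclohexane-1-carboxylate
Conditions: H2 (1 atm), 10% Pd/C, EtOAc, rt
Reagents that add atoms: none
Why: Heterogeneous catalytic hydrogenation saturates the cis-disubstituted C4=C5 bond faster than the allylic C–O bond can be cleaved and then hydrogenolyses the benzyl ether, while the silyl ether and the ester are inert; no stereocentre is created.

Step 11
Reactants: 17 methyl (1R,2S,3R)-2-(tert-butyldimethylsilyloxy)-3-hydroxy-1-methylcyclohexane-1-carboxylate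
Product: 18 methyl (1R,2S)-2-(tert-butyldimethylsilyloxy)-1-methyl-3-oxocyclohexane-1-carboxylate (ring A ketone)
Conditions: Dess–Martin periodinane, NaHCO3, CH2Cl2, rt
Reagents that add atoms: none
Why: Dess–Martin oxidation of the secondary alcohol under buffered, non-basic conditions gives the C3 ketone without epimerising the adjacent C2 centre.

Step 12
Reactants: 19 (4-bromobutoxy)(tert-butyl)dimethylsilane; 20 triphenylphosphine
Product: 21 [4-(tert-butyldimethylsilyloxy)butyl]triphenylphosphonium bromide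
Conditions: MeCN, reflux
Reagents that add atoms: none
Why: SN2 quaternisation of triphenylphosphine by the primary bromide gives the Wittig salt.

Step 13
Reactants: 18 methyl (1R,2S)-2-(tert-butyldimethylsilyloxy)-1-methyl-3-oxocyclohexane-1-carboxylate; 21 [4-(tert-butyldimethylsilyloxy)butyl]triphenylphosphonium bromide
Product: 23 methyl (1R,2R,3Z)-2-(tert-butyldimethylsilyloxy)-3-[4-(tert-butyldimethylsilyloxy)butylidene]-1-methylcyclohexane-1-carboxylate, via phosphorus ylide 22 (not isolated)
Conditions: 21, KN(SiMe3)2, THF, −78 to 0 °C; 18, −78 °C to rt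
Reagents that add atoms: none
Why: Wittig olefination with a salt-free non-stabilised ylide under kinetic control: with α-alkoxy ketones the ylide substituent ends up cis to the oxygen-bearing α-carbon, which here is also the more substituted side, so the chain should be placed cis to C2 (Z).

Step 14
Reactants: 23 methyl (1R,2R,3Z)-2-(tert-butyldimethylsilyloxy)-3-[4-(tert-butyldimethylsilyloxy)butylidene]-1-methylcyclohexane-1-carboxylate
Product: 24 methyl (1R,2R,3Z)-2-(tert-butyldimethylsilyloxy)-3-(4-hydroxybutylidene)-1-methylcyclohexane-1-carboxylate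
Conditions: HF·pyridine, pyridine, THF, 0 °C
Reagents that add atoms: none
Why: Fluoride-mediated desilylation is much faster at the unhindered primary silyl ether than at the secondary one flanked by the quaternary carbon.

Step 15
Reactants: 24 methyl (1R,2R,3Z)-2-(tert-butyldimethylsilyloxy)-3-(4-hydroxybutylidene)-1-methylcyclohexane-1-carboxylate
Product: 25 methyl (1R,2R,3Z)-2-(tert-butyldimethylsilyloxy)-3-(4-iodobutylidene)-1-methylcyclohexane-1-carboxylate
Conditions: I2, PPh3, imidazole, CH2Cl2, 0 °C to rt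
Reagents that add atoms: iodine, II
Why: Appel-type iodination (PPh3/I2/imidazole) converts the primary alcohol through its alkoxyphosphonium salt by SN2 displacement and leaves alkene, ester and silyl ether untouched.

Step 16
Reactants: 25 methyl (1R,2R,3Z)-2-(tert-butyldimethylsilyloxy)-3-(4-iodobutylidene)-1-methylcyclohexane-1-carboxylate; 20 triphenylphosphine
Product: 26 {(4Z)-4-[(2R,3R)-2-(tert-butyldimethylsilyloxy)-3-(methoxycarbonyl)-3-methylcyclohexylidene]butyl}triphenylphosphonium iodide
Conditions: MeCN, 80 °C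
Reagents that add atoms: none
Why: SN2 quaternisation of triphenylphosphine by the primary iodide under neutral conditions that the allylic silyl ether tolerates.

Step 17
Reactants: 12 (3S,4S,5R,6S)-5-(benzyloxy)-4-(tert-butyldimethylsilyloxy)-6-ethenyl-3-methyloxan-2-one
Product: 28 (3S,4S,5R,6R)-5-(benzyloxy)-4-(tert-butyldimethylsilyloxy)-6-ethenyl-3-methyloxan-2-one (lactone of the ring B series; vinyl trans to OTBS and OBn), via hydroxy acid 27 (not isolated)
Conditions: LiOH, THF/H2O, 0 °C; 1 M HCl to pH 4 at 0 °C, extraction; then PPh3, DIAD, toluene, 0 °C to rt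
Reagents that add atoms: lithium hydroxide, [Li+].[OH-]
Why: Saponification opens the lactone and the Mitsunobu reaction closes it again, the carboxylate displacing the alkoxyphosphonium group at allylic C4 in an intramolecular SN2 reaction (6-exo-tet), so that C4 is inverted and the vinyl group becomes trans to the C2 silyloxy group.

Step 18
Reactants: 28 (3S,4S,5R,6R)-5-(benzyloxy)-4-(tert-butyldimethylsilyloxy)-6-ethenyl-3-methyloxan-2-one
Product: 31 (1S,2S,3R)-3-(benzyloxy)-2-(tert-butyldimethylsilyloxy)-1-methylcyclohex-4-ene-1-carboxylic acid (CO2H, OTBS and OBn cis; methyl trans to them), via silyl ketene acetal 29 (not isolated), via trimethylsilyl ester 30 (not isolated)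
Conditions: Me3SiCl, Et3N, THF, −78 °C; LiN(i-Pr)2 added slowly, −78 °C to rt; toluene, 110 °C; then 1 M HCl, THF
Reagents that add atoms: none
Why: Ireland–Claisen rearrangement as in step 8 through the same boat-like transition state; because the vinyl group now stands on the lactone face opposite the C2 silyloxy group, C6 bonds to the other face of C1 and the methyl group ends up trans to the C2 oxygen (1S), as ring B requires.

Step 19
Reactants: 31 (1S,2S,3R)-3-(benzyloxy)-2-(tert-butyldimethylsilyloxy)-1-methylcyclohex-4-ene-1-carboxylic acid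
Product: 32 methyl (1S,2S,3R)-3-(benzyloxy)-2-(tert-butyldimethylsilyloxy)-1-methylcyclohex-4-ene-1-carboxylate
Conditions: MeI, K2CO3, DMF, rt
Reagents that add atoms: iodomethane, CI
Why: SN2 O-methylation of the hindered carboxylate, as in step 9.

Step 20
Reactants: 32 methyl (1S,2S,3R)-3-(benzyloxy)-2-(tert-butyldimethylsilyloxy)-1-methylcyclohex-4-ene-1-carboxylate
Product: 33 methyl (1S,2S,3R)-2-(tert-butyldimethylsilyloxy)-3-hydroxy-1-methylcyclohexane-1-carboxylate
Conditions: H2 (1 atm), 10% Pd/C, EtOAc, rt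
Reagents that add atoms: none
Why: Catalytic hydrogenation of the ring alkene followed by hydrogenolysis of the benzyl ether, as in step 10; the C3 hydroxyl, here cis to the ester, is oxidised without delay in step 21 so that lactonisation onto C9 does not intervene.

Step 21
Reactants: 33 methyl (1S,2S,3R)-2-(tert-butyldimethylsilyloxy)-3-hydroxy-1-methylcyclohexane-1-carboxylate
Product: 34 methyl (1S,2S)-2-(tert-butyldimethylsilyloxy)-1-methyl-3-oxocyclohexane-1-carboxylate (ring B ketone)
Conditions: Dess–Martin periodinane, NaHCO3, CH2Cl2, rt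
Reagents that add atoms: none
Why: Dess–Martin oxidation under buffered conditions gives the C3' ketone without epimerising C2'.

Step 22
Reactants: 26 {(4Z)-4-[(2R,3R)-2-(tert-butyldimethylsilyloxy)-3-(methoxycarbonyl)-3-methylcyclohexylidene]butyl}triphenylphosphonium iodide; 34 methyl (1S,2S)-2-(tert-butyldimethylsilyloxy)-1-methyl-3-oxocyclohexane-1-carboxylate
Product: 36 dimethyl (1R,1'S,2R,2'R,3Z,3'Z)-3,3'-(butane-1,4-diylidene)bis[2-(tert-butyldimethylsilyloxy)-1-methylcyclohexane-1-carboxylate], via phosphorus ylide 35 (not isolated)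
Conditions: 26, KN(SiMe3)2, THF, −78 to 0 °C; 34, −78 °C to rt
Reagents that add atoms: none
Why: Wittig olefination as in step 13: the non-stabilised ylide adds to the α-silyloxy ketone under kinetic control and should again place the chain cis to the oxygen-bearing C2' (Z), joining the two rings through the four-carbon linker.

Step 23
Reactants: 36 dimethyl (1R,1'S,2R,2'R,3Z,3'Z)-3,3'-(butane-1,4-diylidene)bis[2-(tert-butyldimethylsilyloxy)-1-methylcyclohexane-1-carboxylate]
Product: 37 the bis(hydroxymethyl) compound, [(3Z,3'Z)-3,3'-(butane-1,4-diylidene)bis[2-(tert-butyldimethylsilyloxy)-1-methylcyclohexane-3,1-diyl]]dimethanol, ring configurations as in 36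
Conditions: i-Bu2AlH (excess), CH2Cl2, −78 to 0 °C; aq. potassium sodium tartrate (KNaC4H4O6)
Reagents that add atoms: none
Why: Hydride reduction of both hindered methyl esters to primary alcohols at low temperature, where the aluminium alkoxides should not promote silyl migration from the C2 oxygen.

Step 24
Reactants: 37 the bis(hydroxymethyl) compound
Product: 38 (1R,1'S,2R,2'R,3Z,3'Z)-3,3'-(butane-1,4-diylidene)bis[2-(tert-butyldimethylsilyloxy)-1-methylcyclohexane-1-carbaldehyde]
Conditions: Dess–Martin periodinane, NaHCO3, CH2Cl2, rt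
Reagents that add atoms: none
Why: Dess–Martin oxidation of the two neopentyl primary alcohols gives aldehydes that cannot enolise, so C1 and C1' are safe.

Step 25
Reactants: 38 the dialdehyde; 39 1-chloro-3-methylbut-2-ene (prenyl chloride), two equivalents consumed, one for each aldehyde group
Product: 41 1,1'-[(3Z,3'Z)-3,3'-(butane-1,4-diylidene)bis[2-(tert-butyldimethylsilyloxy)-1-methylcyclohexane-3,1-diyl]]bis(4-methylpent-3-en-1-ol), ring configurations as in 36 and carbinol centres as epimer mixtures, via prenylbarium chloride 40 (not isolated)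
Conditions: BaI2, lithium biphenylide (LiC12H10), THF, rt (activated Ba); 39 (slightly more than 2 equiv per dialdehyde), −78 °C; then 38, −78 °C; aq. NH4Cl at −78 °C
Reagents that add atoms: 1-chloro-3-methylbut-2-ene (the second equivalent of 39, which supplies the prenyl group for the second aldehyde), CC(C)=CCCl
Why: Twofold allylbarium addition, one molecule of prenylbarium chloride per aldehyde group: this reagent, unlike the magnesium, zinc or indium reagents, reacts with carbonyl groups at its unsubstituted α-carbon without allylic transposition, and the neopentyl aldehydes add a steric bias against the γ-terminus; quenching cold limits silyl migration to the new alkoxides.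

Step 26
Reactants: 41 the bis(homoallylic alcohol)
Product: 42 1,1'-[(1R,1'S,2R,2'R,3Z,3'Z)-3,3'-(butane-1,4-diylidene)bis[2-(tert-butyldimethylsilyloxy)-1-methylcyclohexane-3,1-diyl]]bis(4-methylpent-3-en-1-one)
Conditions: Dess–Martin periodinane, NaHCO3, CH2Cl2, 0 °C
Reagents that add atoms: none
Why: Dess–Martin oxidation under bicarbonate buffer converts the homoallylic alcohols into β,γ-unsaturated ketones without moving the double bonds into conjugation, and it erases the carbinol centres formed in step 25.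

Step 27
Reactants: 42 the bis(silyl ether) of the target
Product: 43 CNP0297042.3, 1,1'-[(1R,1'S,2R,2'R,3Z,3'Z)-3,3'-(butane-1,4-diylidene)bis(2-hydroxy-1-methylcyclohexane-3,1-diyl)]bis(4-methylpent-3-en-1-one)
Conditions: HF·pyridine, pyridine, THF, 0 °C to rt
Reagents that add atoms: none
Why: Fluoride-mediated desilylation with buffered HF·pyridine is chosen because basic fluoride sources could trigger retro-aldol cleavage of the β-hydroxy ketones or conjugation of the β,γ-enones; the four stereocentres and both Z-alkenes are not touched.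

**Compound list**

1 | (R)-4-benzylthiazolidine-2-thione | S=C1N[C@H](Cc2ccccc2)CS1 | starting material
2 | (benzyloxy)acetyl chloride | ClC(=O)COCc1ccccc1 | starting material
3 | (R)-4-benzyl-3-[(benzyloxy)acetyl]thiazolidine-2-thione | O=C(COCc1ccccc1)N1C(=S)SC[C@H]1Cc1ccccc1 | intermediate
4 | acrolein (prop-2-enal) | C=CC=O | starting material
5 | (R)-4-benzyl-3-[(2R,3S)-2-(benzyloxy)-3-hydroxypent-4-enoyl]thiazolidine-2-thione | O=C([C@H](OCc1ccccc1)[C@@H](O)C=C)N1C(=S)SC[C@H]1Cc1ccccc1 | intermediate
6 | (R)-4-benzyl-3-[(2R,3S)-2-(benzyloxy)-3-(triethylsilyloxy)pent-4-enoyl]thiazolidine-2-thione | O=C([C@H](OCc1ccccc1)[C@@H](O[Si](CC)(CC)CC)C=C)N1C(=S)SC[C@H]1Cc1ccccc1 | intermediate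
7 | (2R,3S)-2-(benzyloxy)-3-(triethylsilyloxy)pent-4-enal | O=C[C@H](OCc1ccccc1)[C@@H](O[Si](CC)(CC)CC)C=C | intermediate
8 | (S)-4-benzyl-3-propanoyloxazolidin-2-one | CCC(=O)N1C(=O)OC[C@@H]1Cc1ccccc1 | starting material
9 | (S)-4-benzyl-3-[(2S,3S,4S,5S)-4-(benzyloxy)-3-hydroxy-2-methyl-5-(triethylsilyloxy)hept-6-enoyl]oxazolidin-2-one | O=C([C@@H](C)[C@H](O)[C@H](OCc1ccccc1)[C@@H](O[Si](CC)(CC)CC)C=C)N1C(=O)OC[C@@H]1Cc1ccccc1 | intermediate
10 | (S)-4-benzyl-3-[(2S,3S,4R,5S)-4-(benzyloxy)-3-(tert-butyldimethylsilyloxy)-2-methyl-5-(triethylsilyloxy)hept-6-enoyl]oxazolidin-2-one | O=C([C@@H](C)[C@H](O[Si](C)(C)C(C)(C)C)[C@H](OCc1ccccc1)[C@@H](O[Si](CC)(CC)CC)C=C)N1C(=O)OC[C@@H]1Cc1ccccc1 | intermediate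
11 | (S)-4-benzyl-3-[(2S,3S,4R,5S)-4-(benzyloxy)-3-(tert-butyldimethylsilyloxy)-5-hydroxy-2-methylhept-6-enoyl]oxazolidin-2-one (hydroxy imide) | O=C([C@@H](C)[C@H](O[Si](C)(C)C(C)(C)C)[C@H](OCc1ccccc1)[C@@H](O)C=C)N1C(=O)OC[C@@H]1Cc1ccccc1 | intermediate
12 | (3S,4S,5R,6S)-5-(benzyloxy)-4-(tert-butyldimethylsilyloxy)-6-ethenyl-3-methyloxan-2-one (lactone, ring A series) | C=C[C@@H]1OC(=O)[C@@H](C)[C@H](O[Si](C)(C)C(C)(C)C)[C@@H]1OCc1ccccc1 | intermediate
13 | trimethylsilyl ketene acetal of 12: 3-(benzyloxy)-4-(tert-butyldimethylsilyloxy)-2-ethenyl-5-methyl-6-(trimethylsilyloxy)-3,4-dihydro-2H-pyran, ring centres as in 12 | C=C[C@@H]1OC(O[Si](C)(C)C)=C(C)[C@H](O[Si](C)(C)C(C)(C)C)[C@@H]1OCc1ccccc1 | intermediate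
14 | trimethylsilyl (1R,2S,3R)-3-(benzyloxy)-2-(tert-butyldimethylsilyloxy)-1-methylcyclohex-4-ene-1-carboxylate | C[Si](C)(C)OC(=O)[C@]1(C)CC=C[C@@H](OCc2ccccc2)[C@H]1O[Si](C)(C)C(C)(C)C | intermediate
15 | (1R,2S,3R)-3-(benzyloxy)-2-(tert-butyldimethylsilyloxy)-1-methylcyclohex-4-ene-1-carboxylic acid | OC(=O)[C@]1(C)CC=C[C@@H](OCc2ccccc2)[C@H]1O[Si](C)(C)C(C)(C)C | intermediate
16 | methyl (1R,2S,3R)-3-(benzyloxy)-2-(tert-butyldimethylsilyloxy)-1-methylcyclohex-4-ene-1-carboxylate | COC(=O)[C@]1(C)CC=C[C@@H](OCc2ccccc2)[C@H]1O[Si](C)(C)C(C)(C)C | intermediate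
17 | methyl (1R,2S,3R)-2-(tert-butyldimethylsilyloxy)-3-hydroxy-1-methylcyclohexane-1-carboxylate | COC(=O)[C@]1(C)CCC[C@@H](O)[C@H]1O[Si](C)(C)C(C)(C)C | intermediate
18 | methyl (1R,2S)-2-(tert-butyldimethylsilyloxy)-1-methyl-3-oxocyclohexane-1-carboxylate | COC(=O)[C@]1(C)CCCC(=O)[C@H]1O[Si](C)(C)C(C)(C)C | intermediate
19 | (4-bromobutoxy)(tert-butyl)dimethylsilane | BrCCCCO[Si](C)(C)C(C)(C)C | starting material
20 | triphenylphosphine | c1ccc(cc1)P(c1ccccc1)c1ccccc1 | starting material
21 | [4-(tert-butyldimethylsilyloxy)butyl]triphenylphosphonium bromide | [Br-].CC(C)(C)[Si](C)(C)OCCCC[P+](c1ccccc1)(c1ccccc1)c1ccccc1 | intermediate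
22 | [4-(tert-butyldimethylsilyloxy)butylidene]triphenylphosphorane | CC(C)(C)[Si](C)(C)OCCCC=P(c1ccccc1)(c1ccccc1)c1ccccc1 | intermediate
23 | methyl (1R,2R,3Z)-2-(tert-butyldimethylsilyloxy)-3-[4-(tert-butyldimethylsilyloxy)butylidene]-1-methylcyclohexane-1-carboxylate | COC(=O)[C@]1(C)CCC/C(=C/CCCO[Si](C)(C)C(C)(C)C)[C@H]1O[Si](C)(C)C(C)(C)C | intermediate
24 | methyl (1R,2R,3Z)-2-(tert-butyldimethylsilyloxy)-3-(4-hydroxybutylidene)-1-methylcyclohexane-1-carboxylate | COC(=O)[C@]1(C)CCC/C(=C/CCCO)[C@H]1O[Si](C)(C)C(C)(C)C | intermediate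
25 | methyl (1R,2R,3Z)-2-(tert-butyldimethylsilyloxy)-3-(4-iodobutylidene)-1-methylcyclohexane-1-carboxylate | COC(=O)[C@]1(C)CCC/C(=C/CCCI)[C@H]1O[Si](C)(C)C(C)(C)C | intermediate
26 | {(4Z)-4-[(2R,3R)-2-(tert-butyldimethylsilyloxy)-3-(methoxycarbonyl)-3-methylcyclohexylidene]butyl}triphenylphosphonium iodide | [I-].COC(=O)[C@]1(C)CCC/C(=C/CCC[P+](c2ccccc2)(c2ccccc2)c2ccccc2)[C@H]1O[Si](C)(C)C(C)(C)C | intermediate
27 | (2S,3S,4R,5S)-4-(benzyloxy)-3-(tert-butyldimethylsilyloxy)-5-hydroxy-2-methylhept-6-enoic acid | OC(=O)[C@@H](C)[C@H](O[Si](C)(C)C(C)(C)C)[C@H](OCc1ccccc1)[C@@H](O)C=C | intermediate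
28 | (3S,4S,5R,6R)-5-(benzyloxy)-4-(tert-butyldimethylsilyloxy)-6-ethenyl-3-methyloxan-2-one (lactone, ring B series) | C=C[C@H]1OC(=O)[C@@H](C)[C@H](O[Si](C)(C)C(C)(C)C)[C@@H]1OCc1ccccc1 | intermediate
29 | trimethylsilyl ketene acetal of 28: 3-(benzyloxy)-4-(tert-butyldimethylsilyloxy)-2-ethenyl-5-methyl-6-(trimethylsilyloxy)-3,4-dihydro-2H-pyran, ring centres as in 28 | C=C[C@H]1OC(O[Si](C)(C)C)=C(C)[C@H](O[Si](C)(C)C(C)(C)C)[C@@H]1OCc1ccccc1 | intermediate
30 | trimethylsilyl (1S,2S,3R)-3-(benzyloxy)-2-(tert-butyldimethylsilyloxy)-1-methylcyclohex-4-ene-1-carboxylate | C[Si](C)(C)OC(=O)[C@@]1(C)CC=C[C@@H](OCc2ccccc2)[C@H]1O[Si](C)(C)C(C)(C)C | intermediate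
31 | (1S,2S,3R)-3-(benzyloxy)-2-(tert-butyldimethylsilyloxy)-1-methylcyclohex-4-ene-1-carboxylic acid | OC(=O)[C@@]1(C)CC=C[C@@H](OCc2ccccc2)[C@H]1O[Si](C)(C)C(C)(C)C | intermediate
32 | methyl (1S,2S,3R)-3-(benzyloxy)-2-(tert-butyldimethylsilyloxy)-1-methylcyclohex-4-ene-1-carboxylate | COC(=O)[C@@]1(C)CC=C[C@@H](OCc2ccccc2)[C@H]1O[Si](C)(C)C(C)(C)C | intermediate
33 | methyl (1S,2S,3R)-2-(tert-butyldimethylsilyloxy)-3-hydroxy-1-methylcyclohexane-1-carboxylate | COC(=O)[C@@]1(C)CCC[C@@H](O)[C@H]1O[Si](C)(C)C(C)(C)C | intermediate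
34 | methyl (1S,2S)-2-(tert-butyldimethylsilyloxy)-1-methyl-3-oxocyclohexane-1-carboxylate | COC(=O)[C@@]1(C)CCCC(=O)[C@H]1O[Si](C)(C)C(C)(C)C | intermediate
35 | {(4Z)-4-[(2R,3R)-2-(tert-butyldimethylsilyloxy)-3-(methoxycarbonyl)-3-methylcyclohexylidene]butylidene}triphenylphosphorane | COC(=O)[C@]1(C)CCC/C(=C/CCC=P(c2ccccc2)(c2ccccc2)c2ccccc2)[C@H]1O[Si](C)(C)C(C)(C)C | intermediate
36 | dimethyl (1R,1'S,2R,2'R,3Z,3'Z)-3,3'-(butane-1,4-diylidene)bis[2-(tert-butyldimethylsilyloxy)-1-methylcyclohexane-1-carboxylate] | COC(=O)[C@]1(C)CCC/C(=C/CC/C=C2/CCC[C@](C)(C(=O)OC)[C@@H]2O[Si](C)(C)C(C)(C)C)[C@H]1O[Si](C)(C)C(C)(C)C | intermediate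
37 | [(3Z,3'Z)-3,3'-(butane-1,4-diylidene)bis[2-(tert-butyldimethylsilyloxy)-1-methylcyclohexane-3,1-diyl]]dimethanol, ring configurations as in 36 | OC[C@]1(C)CCC/C(=C/CC/C=C2/CCC[C@](C)(CO)[C@@H]2O[Si](C)(C)C(C)(C)C)[C@H]1O[Si](C)(C)C(C)(C)C | intermediate
38 | (1R,1'S,2R,2'R,3Z,3'Z)-3,3'-(butane-1,4-diylidene)bis[2-(tert-butyldimethylsilyloxy)-1-methylcyclohexane-1-carbaldehyde] | O=C[C@]1(C)CCC/C(=C/CC/C=C2/CCC[C@](C)(C=O)[C@@H]2O[Si](C)(C)C(C)(C)C)[C@H]1O[Si](C)(C)C(C)(C)C | intermediate
39 | 1-chloro-3-methylbut-2-ene (prenyl chloride) | CC(C)=CCCl | starting material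
40 | (3-methylbut-2-en-1-yl)barium chloride (prenylbarium chloride) | CC(C)=CC[Ba]Cl | intermediate
41 | 1,1'-[(3Z,3'Z)-3,3'-(butane-1,4-diylidene)bis[2-(tert-butyldimethylsilyloxy)-1-methylcyclohexane-3,1-diyl]]bis(4-methylpent-3-en-1-ol), ring configurations as in 36, carbinol centres as epimer mixtures | CC(C)=CCC(O)[C@]1(C)CCC/C(=C/CC/C=C2/CCC[C@](C)(C(O)CC=C(C)C)[C@@H]2O[Si](C)(C)C(C)(C)C)[C@H]1O[Si](C)(C)C(C)(C)C | intermediate
42 | 1,1'-[(1R,1'S,2R,2'R,3Z,3'Z)-3,3'-(butane-1,4-diylidene)bis[2-(tert-butyldimethylsilyloxy)-1-methylcyclohexane-3,1-diyl]]bis(4-methylpent-3-en-1-one) | CC(C)=CCC(=O)[C@]1(C)CCC/C(=C/CC/C=C2/CCC[C@](C)(C(=O)CC=C(C)C)[C@@H]2O[Si](C)(C)C(C)(C)C)[C@H]1O[Si](C)(C)C(C)(C)C | intermediate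
43 | CNP0297042.3, 1,1'-[(1R,1'S,2R,2'R,3Z,3'Z)-3,3'-(butane-1,4-diylidene)bis(2-hydroxy-1-methylcyclohexane-3,1-diyl)]bis(4-methylpent-3-en-1-one) | CC(C)=CCC(=O)[C@]1(C)CCC/C(=C/CC/C=C2/CCC[C@](C)(C(=O)CC=C(C)C)[C@@H]2O)[C@H]1O | target

**Step count and risks**

Total: 27 steps. Longest linear sequence: 21 steps (steps 1–11, 13–16, 22–27).

Steps most likely to fail:

Step 13 (the same concern applies to step 22). The basic ylide may enolise the hindered α-silyloxy ketone in place of adding to it, or the Z/E discrimination in oxaphosphetane formation may be weak. Fallback, a stepwise Horner–Wittig olefination with separation before the elimination, sets out from 18 and returns at 23. Bromide 19 is heated with ethyl diphenylphosphinite (Michaelis–Arbuzov reaction) to give {4-[(tert-butyldimethylsilyl)oxy]butyl}diphenylphosphine oxide F1. Its lithio derivative (n-BuLi, THF, −78 °C), smaller and more nucleophilic than the ylide, is added to 18. The diastereomeric adducts are separated by chromatography, and the one in which the C3 oxygen and the phosphorus are eclipsed when Cb lies over C2, the β-hydroxy phosphine oxide F2, is treated with KH in DMF. The stereospecific syn-elimination should then give 23 as the Z isomer only.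

Step 17. The hydroxy acid may close again with retention before the alcohol is activated, or acyl activation may compete with displacement at C4, so that 12 is formed beside 28. Fallback, oxidation and chelation-controlled reduction in place of SN2 inversion, sets out from 12 and returns at 28. Aminolysis with Me(MeO)NH·HCl and AlMe3 opens 12 to the hydroxy Weinreb amide F3. Dess–Martin oxidation gives the vinyl ketone F4. Reduction with Zn(BH4)2 through the five-membered chelate between the ketone and the α-benzyloxy group should deliver the anti alcohol F5, the C5 epimer of F3. Camphorsulfonic acid in warm toluene then closes F5 to 28 with loss of N,O-dimethylhydroxylamine.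

Step 25. Part of the prenyl metal may react through its γ-terminus at one of the two aldehydes, or excess activated barium may reduce the aldehydes by electron transfer. Fallback, allylation followed by cross-metathesis, which raises no regiochemical question, sets out from 38 and returns at 41. Allylmagnesium bromide (CH2=CHCH2MgBr, at least two equivalents, THF, −78 °C) adds to both aldehydes to give the bis(homoallylic alcohol) F6. Cross-metathesis in 2-methylbut-2-ene with the second-generation Grubbs catalyst RuCl2(=CHPh)(H2IMes)(PCy3) should convert both terminal vinyl groups into 2-methylprop-1-enyl groups and return 41; the trisubstituted ring alkylidenes are expected to be inert.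

Further compounds
F1 | step 13 | {4-[(tert-butyldimethylsilyl)oxy]butyl}diphenylphosphine oxide | CC(C)(C)[Si](C)(C)OCCCCP(=O)(c1ccccc1)c1ccccc1
F2 | step 13 | methyl (1R,2S)-2-(tert-butyldimethylsilyloxy)-3-[4-(tert-butyldimethylsilyloxy)-1-(diphenylphosphoryl)butyl]-3-hydroxy-1-methylcyclohexane-1-carboxylate, the diastereomer whose syn-elimination gives the Z-alkene | COC(=O)[C@]1(C)CCC[C@](O)([C@H](CCCO[Si](C)(C)C(C)(C)C)P(=O)(c2ccccc2)c2ccccc2)[C@H]1O[Si](C)(C)C(C)(C)C
F3 | step 17 | (2S,3S,4R,5S)-4-(benzyloxy)-3-(tert-butyldimethylsilyloxy)-5-hydroxy-N-methoxy-N,2-dimethylhept-6-enamide | CON(C)C(=O)[C@@H](C)[C@H](O[Si](C)(C)C(C)(C)C)[C@H](OCc1ccccc1)[C@@H](O)C=C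
F4 | step 17 | (2S,3S,4S)-4-(benzyloxy)-3-(tert-butyldimethylsilyloxy)-N-methoxy-N,2-dimethyl-5-oxohept-6-enamide | CON(C)C(=O)[C@@H](C)[C@H](O[Si](C)(C)C(C)(C)C)[C@H](OCc1ccccc1)C(=O)C=C
F5 | step 17 | (2S,3S,4R,5R)-4-(benzyloxy)-3-(tert-butyldimethylsilyloxy)-5-hydroxy-N-methoxy-N,2-dimethylhept-6-enamide | CON(C)C(=O)[C@@H](C)[C@H](O[Si](C)(C)C(C)(C)C)[C@H](OCc1ccccc1)[C@H](O)C=C
F6 | step 25 | 1,1'-[(3Z,3'Z)-3,3'-(butane-1,4-diylidene)bis[2-(tert-butyldimethylsilyloxy)-1-methylcyclohexane-3,1-diyl]]bis(but-3-en-1-ol), ring configurations as in 36, carbinol centres as epimer mixtures | C=CCC(O)[C@]1(C)CCC/C(=C/CC/C=C2/CCC[C@](C)(C(O)CC=C)[C@@H]2O[Si](C)(C)C(C)(C)C)[C@H]1O[Si](C)(C)C(C)(C)C
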